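The depside ester is cut last, and the route rests on assembling ring B of the phenolic half in one operation. Ring B carries three contiguous substituents: pentyl on C6, the carboxyl carbon on C1 and OMe on C2. An aryne spanning C1–C6 with that OMe beside it takes n-pentyllithium at C6 and CO2 at C1, so both C–C bonds form in one flask under control of the C2 oxygen. The precursor is a vicinal dibromoanisole with a methoxymethyl-protected phenol at the future C4, reached by sterically governed C–H borylation/oxidation. Ring A comes from olivetol as a dibenzylated acid; esterification and one hydrogenolysis finish the synthesis.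

Key step: step 4

Assumption: 2,3-dibromoanisole is taken as a purchasable arene (otherwise one O-methylation from 2,3-dibromophenol), and n-pentyllithium is prepared within the route.

Step 1
Reactants: 1 2,3-dibromoanisole (1,2-dibromo-3-methoxybenzene)
Product: 3 3,4-dibromo-5-methoxyphenol, via pinacol arylboronate 2 (not isolated)
Conditions: [Ir(OMe)(cod)]2 (cat.), 4,4'-di-tert-butyl-2,2'-bipyridine (cat.), B2pin2 (1 equiv), THF, 80 °C; then Oxone (2KHSO5·KHSO4·K2SO4), acetone/H2O, 0 °C to rt
Reagents that add atoms: bis(pinacolato)diboron, CC1(C)OB(OC1(C)C)B1OC(C)(C)C(C)(C)O1 (boryl group of 2 only); potassium peroxymonosulfate KHSO5, [K+].[O-]S(=O)(=O)OO (hydroxyl oxygen of 3)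
Why: Iridium-catalysed aromatic C–H borylation is governed by sterics, and in the 1,2,3-trisubstituted ring of 1 only C5–H has no ortho neighbour, so boron should enter there with the C–Br bonds untouched, after which peroxymonosulfate oxidation of the C–B bond in the same flask gives the phenol with its hydroxyl meta to OMe and para to the central bromine, a placement that electrophilic bromination of a 3,5-disubstituted phenol could not guarantee.

Step 2
Reactants: 3 3,4-dibromo-5-methoxyphenol
Product: 4 1,2-dibromo-3-methoxy-5-(methoxymethoxy)benzene
Conditions: NaH, THF, 0 °C; then MOMCl, 0 °C to rt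
Reagents that add atoms: chloromethyl methyl ether, COCCl
Why: Williamson-type O-alkylation of the sodium phenoxide with the reactive α-chloro ether forms the methoxymethyl acetal, which tolerates organolithiums at low temperature and leaves both aryl bromides in place.

Step 3
Reactants: 5 1-chloropentane
Product: 6 n-pentyllithium (hexane solution, filtered and titrated)
Conditions: Li (dispersion, about 1% Na), hexane, 30–40 °C, argon
Reagents that add atoms: lithium, [Li]
Why: Direct reductive metalation of a primary alkyl chloride by lithium metal in a hydrocarbon is the standard preparation of n-alkyllithiums, the insoluble LiCl being filtered off before use.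

Step 4
Reactants: 4 1,2-dibromo-3-methoxy-5-(methoxymethoxy)benzene; 6 n-pentyllithium
Product: 10 2-methoxy-4-(methoxymethoxy)-6-pentylbenzoic acid, via ortho-bromoaryllithium 7 (not isolated), via 3-methoxy-5-(methoxymethoxy)benzyne 8 (not isolated), via 2-lithioanisole adduct 9 (not isolated)
Conditions: 6 (3 equiv), THF, −78 °C, slow addition of 4, then to −20 °C; CO2 (dry gas), −78 °C to rt; cold 1 M HCl to pH 3
Reagents that add atoms: carbon dioxide, O=C=O
Why: Bromine–lithium exchange on 4, faster than any deprotonation, gives 7, which loses LiBr on warming to the single aryne 8 whose position is dictated by the two adjacent bromines; a second equivalent of 6 then adds across the strained triple bond and the aryllithium 9 so formed is carboxylated by CO2. The closest known reaction type is the addition of alkyllithiums to 3-alkoxybenzynes with electrophilic capture of the resulting 2-lithioanisole, a three-component aryne carbolithiation. No ring is closed and no stereocentre is created. The selectivity required is regiochemical: pentyl must enter at the aryne carbon remote from OMe (future C6) so that lithium, and then the carboxyl carbon, sits on the carbon next to OMe (future C1). The C2 methoxy group secures this, because its inductively withdrawing C–O bond and O–Li coordination stabilise the developing sp2 carbanion beside it, whereas the methoxymethoxy group is two carbons away from the triple bond and exerts no comparable pull. Keeping 6 in excess and adding 4 slowly at low temperature should let pentyllithium, not the aryllithiums 7 or 9, intercept the aryne.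

Step 5
Reactants: 10 2-methoxy-4-(methoxymethoxy)-6-pentylbenzoic acid
Product: 11 benzyl 2-methoxy-4-(methoxymethoxy)-6-pentylbenzoate
Conditions: BnBr, K2CO3, DMF, rt
Reagents that add atoms: benzyl bromide, BrCc1ccccc1
Why: Carboxylate O-alkylation (SN2 at the benzylic carbon of benzyl bromide) sidesteps attack at the di-ortho-substituted carbonyl carbon and leaves the base-stable methoxymethyl acetal intact.

Step 6
Reactants: 11 benzyl 2-methoxy-4-(methoxymethoxy)-6-pentylbenzoate
Product: 12 benzyl 4-hydroxy-2-methoxy-6-pentylbenzoate
Conditions: HCl (cat., conc. aq.), MeOH/THF, 40 °C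
Reagents that add atoms: none
Why: Acid-catalysed acetal exchange with methanol removes the methoxymethyl group as dimethoxymethane, while the doubly ortho-substituted benzyl ester is too hindered to transesterify and the methyl ether is inert.

Step 7
Reactants: 13 olivetol (5-pentylbenzene-1,3-diol)
Product: 15 2,4-dihydroxy-6-pentylbenzaldehyde, via aryl iminium chloride 14 (not isolated)
Conditions: POCl3, DMF, 0 °C to rt; then H2O, 50 °C
Reagents that add atoms: N,N-dimethylformamide, CN(C)C=O (formyl carbon); water, O (formyl oxygen)
Why: Vilsmeier–Haack formylation of the electron-rich resorcinol ring should occur mainly para to one hydroxyl and ortho to the other, next to the pentyl chain (the position favoured in orcinol-type resorcinols), and not between the two hydroxyls, and hydrolysis of the iminium salt 14 releases the aldehyde.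

Step 8
Reactants: 15 2,4-dihydroxy-6-pentylbenzaldehyde
Product: 16 2,4-bis(benzyloxy)-6-pentylbenzaldehyde
Conditions: BnBr (excess), K2CO3, DMF, 60 °C
Reagents that add atoms: benzyl bromide, BrCc1ccccc1
Why: Williamson ether synthesis with excess benzyl bromide and warming alkylates both phenols, including the hydrogen-bonded ortho hydroxyl, and installs groups that leave together with the benzyl ester at the end.

Step 9
Reactants: 16 2,4-bis(benzyloxy)-6-pentylbenzaldehyde
Product: 17 2,4-bis(benzyloxy)-6-pentylbenzoic acid
Conditions: NaClO2, NaH2PO4, 2-methyl-2-butene, t-BuOH/THF/H2O, rt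
Reagents that add atoms: sodium chlorite, [Na+].[O-]Cl=O
Why: Pinnick oxidation converts the hindered aromatic aldehyde into the acid under buffered conditions, with 2-methyl-2-butene consuming the hypochlorous acid that would otherwise chlorinate the electron-rich ring, and benzyl ethers are unaffected.

Step 10
Reactants: 17 2,4-bis(benzyloxy)-6-pentylbenzoic acid; 12 benzyl 4-hydroxy-2-methoxy-6-pentylbenzoate
Product: 19 benzyl 4-{[2,4-bis(benzyloxy)-6-pentylbenzoyl]oxy}-2-methoxy-6-pentylbenzoate, via mixed trifluoroacetic anhydride 18 (not isolated)
Conditions: (CF3CO)2O, toluene, 0 °C to rt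
Reagents that add atoms: trifluoroacetic anhydride, O=C(OC(=O)C(F)(F)F)C(F)(F)F (trifluoroacetyl group of 18 only)
Why: Mixed-anhydride esterification, in which the electron-rich acid forms the acyl trifluoroacetate 18, an acylium-like donor able to overcome the two ortho substituents, which acylates the phenolic oxygen of 12 to give the depside ester, the usual way to join hindered benzoic acids to phenols.

Step 11
Reactants: 19 benzyl 4-{[2,4-bis(benzyloxy)-6-pentylbenzoyl]oxy}-2-methoxy-6-pentylbenzoate
Product: 20 4-[(2,4-dihydroxy-6-pentylbenzoyl)oxy]-2-methoxy-6-pentylbenzoic acid (target)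
Conditions: H2 (1 atm), Pd/C (10 wt% Pd), EtOAc, rt
Reagents that add atoms: none
Why: Palladium-catalysed hydrogenolysis cleaves the two benzyl ethers and the benzyl ester as toluene in one operation, while the aryl ester link, the methyl ether and both arenes are stable under one atmosphere of hydrogen at room temperature.

Compound list
1 | 2,3-dibromoanisole (1,2-dibromo-3-methoxybenzene) | COc1cccc(Br)c1Br | starting material
2 | 2-(3,4-dibromo-5-methoxyphenyl)-4,4,5,5-tetramethyl-1,3,2-dioxaborolane | COc1cc(B2OC(C)(C)C(C)(C)O2)cc(Br)c1Br | intermediate
3 | 3,4-dibromo-5-methoxyphenol | COc1cc(O)cc(Br)c1Br | intermediate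
4 | 1,2-dibromo-3-methoxy-5-(methoxymethoxy)benzene | COCOc1cc(Br)c(Br)c(OC)c1 | intermediate
5 | 1-chloropentane | CCCCCCl | starting material
6 | n-pentyllithium | [Li]CCCCC | intermediate
7 | 2-bromo-6-methoxy-4-(methoxymethoxy)phenyllithium | [Li]c1c(Br)cc(OCOC)cc1OC | intermediate
8 | 3-methoxy-5-(methoxymethoxy)benzyne (1,2-didehydro-3-methoxy-5-(methoxymethoxy)benzene) | COCOC1=CC#CC(OC)=C1 | intermediate
9 | 2-methoxy-4-(methoxymethoxy)-6-pentylphenyllithium | [Li]c1c(CCCCC)cc(OCOC)cc1OC | intermediate
10 | 2-methoxy-4-(methoxymethoxy)-6-pentylbenzoic acid | CCCCCc1cc(OCOC)cc(OC)c1C(=O)O | intermediate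
11 | benzyl 2-methoxy-4-(methoxymethoxy)-6-pentylbenzoate | CCCCCc1cc(OCOC)cc(OC)c1C(=O)OCc1ccccc1 | intermediate
12 | benzyl 4-hydroxy-2-methoxy-6-pentylbenzoate | CCCCCc1cc(O)cc(OC)c1C(=O)OCc1ccccc1 | intermediate
13 | olivetol (5-pentylbenzene-1,3-diol) | CCCCCc1cc(O)cc(O)c1 | starting material
14 | [(2,4-dihydroxy-6-pentylphenyl)methylidene]dimethyliminium chloride | CCCCCc1cc(O)cc(O)c1C=[N+](C)C.[Cl-] | intermediate
15 | 2,4-dihydroxy-6-pentylbenzaldehyde | CCCCCc1cc(O)cc(O)c1C=O | intermediate
16 | 2,4-bis(benzyloxy)-6-pentylbenzaldehyde | CCCCCc1cc(OCc2ccccc2)cc(OCc2ccccc2)c1C=O | intermediate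
17 | 2,4-bis(benzyloxy)-6-pentylbenzoic acid | CCCCCc1cc(OCc2ccccc2)cc(OCc2ccccc2)c1C(=O)O | intermediate
18 | 2,4-bis(benzyloxy)-6-pentylbenzoic trifluoroacetic anhydride | CCCCCc1cc(OCc2ccccc2)cc(OCc2ccccc2)c1C(=O)OC(=O)C(F)(F)F | intermediate
19 | benzyl 4-{[2,4-bis(benzyloxy)-6-pentylbenzoyl]oxy}-2-methoxy-6-pentylbenzoate | CCCCCc1cc(OCc2ccccc2)cc(OCc2ccccc2)c1C(=O)Oc1cc(CCCCC)c(C(=O)OCc2ccccc2)c(OC)c1 | intermediate
20 | 4-[(2,4-dihydroxy-6-pentylbenzoyl)oxy]-2-methoxy-6-pentylbenzoic acid | CCCCCc1cc(O)cc(O)c1C(=O)Oc1cc(CCCCC)c(C(=O)O)c(OC)c1 | target

Total step count: 11. Longest linear sequence: 7 steps (steps 1, 2, 4, 5, 6, 10 and 11, from 1 to 20).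

Steps most likely to fail

Step 4. The aryne may be consumed by the aryllithiums 7 or 9 in place of pentyllithium (biaryl formation), 9 may be alkylated by the 1-bromopentane released in the exchange, or excess base may lithiate next to the methoxymethoxy group and cause over-carboxylation. The fallback builds ring B without an aryne and sets out from 15, the aldehyde made in step 7. Selective protection of its 4-hydroxyl (MOMCl, one equivalent, K2CO3, acetone; the 2-hydroxyl is held in a hydrogen bond to the formyl group) should give 2-hydroxy-4-(methoxymethoxy)-6-pentylbenzaldehyde F1. Methylation (MeI, K2CO3, DMF) should give 2-methoxy-4-(methoxymethoxy)-6-pentylbenzaldehyde F2, and Pinnick oxidation (NaClO2, NaH2PO4, 2-methyl-2-butene) comes back to the route at 10.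

Step 10. Acyl transfer from the hindered donor may be slow, so that trifluoroacetylation of the phenol or acid-promoted loss of the ortho benzyl ether competes. The fallback sets out from 17: oxalyl chloride with catalytic DMF in CH2Cl2 should give 2,4-bis(benzyloxy)-6-pentylbenzoyl chloride F3, which is isolated and combined with the potassium phenoxide of 12 (K2CO3, acetone, reflux). This acylation under basic instead of acidic conditions comes back to the route at 19.

Step 7. Formylation between the two hydroxyls, or a second formylation, would erode regiocontrol and lower the supply of ring A. The fallback sets out from 13: carboxylation with methyl magnesium carbonate (MeOMgOCO2Me, DMF, 120 °C, then acid) delivers the carboxyl ortho to a hydroxyl through a magnesium chelate and should give 2,4-dihydroxy-6-pentylbenzoic acid F4. Exhaustive benzylation (BnBr, K2CO3, DMF) should give benzyl 2,4-bis(benzyloxy)-6-pentylbenzoate F5, and saponification (KOH, DMSO/H2O, 80 °C, then acid) comes back to the route at 17.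

Further compounds
F1 | step 4 | 2-hydroxy-4-(methoxymethoxy)-6-pentylbenzaldehyde | CCCCCc1cc(OCOC)cc(O)c1C=O
F2 | step 4 | 2-methoxy-4-(methoxymethoxy)-6-pentylbenzaldehyde | CCCCCc1cc(OCOC)cc(OC)c1C=O
F3 | step 10 | 2,4-bis(benzyloxy)-6-pentylbenzoyl chloride | CCCCCc1cc(OCc2ccccc2)cc(OCc2ccccc2)c1C(Cl)=O
F4 | step 7 | 2,4-dihydroxy-6-pentylbenzoic acid (olivetolic acid) | CCCCCc1cc(O)cc(O)c1C(=O)O
F5 | step 7 | benzyl 2,4-bis(benzyloxy)-6-pentylbenzoate | CCCCCc1cc(OCc2ccccc2)cc(OCc2ccccc2)c1C(=O)OCc1ccccc1
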